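**Plan**
- Retrosynthetic cuts: (i) the C=O of the Ar–CH2–C(=O)–Ar bridge, back to a C2-symmetric diarylalkyne (alkyne hydration); (ii) in each central ring the ring bonds C1–C2 and C5–C6, back to an ynone alkyne (C1, C6) and a 2-siloxyfuran (C2–C5 with both oxygens); (iii) the two C(sp)–C(carbinol) bonds of a linear triyne.
- Forward order: a C6 triyne chain is joined to two aryl carbinols and oxidised to the triynedione; both pentasubstituted rings then arise at once around the central alkyne; O-methylation; hydration of the central alkyne.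
- Enabling feature: the two central rings (ring B on CH2, ring C on the bridge C=O) are constitutionally identical 2-aroylhydroquinone rings (C1 2,6-dimethoxybenzoyl, C2 OH, C3 H, C4 Me, C5 OMe, C6 bridge; oxygens para at C2/C5). The CH2–C(=O) bridge is therefore the hydrate of a symmetric alkyne, and each ring is the retron of an oxyfuran + alkyne [4+2]/ring-opening.
- Stereochemistry: the target has no stereocentre; nothing has to be set.

Key step: step 5

Remark on the chemistry: the target SMILES has no stereocentre and the aryl–carbonyl axes are taken as freely rotating, so the compound is treated as achiral. Carbinol and bridgehead centres of intermediates form without control and are erased again. Ring numbering C1–C6 as defined above is used throughout.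

**Route**

Step 1
Reactants: 1 hexa-2,4-diyne-1,6-diol
Product: 2 hexa-2,4-diyne-1,6-diyl bis(4-methylbenzenesulfonate)
Conditions: TsCl (2.2 equiv), KOH, THF/H2O, 0 °C; product kept cold and dark
Reagents that add atoms: p-toluenesulfonyl chloride, Cc1ccc(cc1)S(=O)(=O)Cl
Why: Sulfonylation of a primary propargylic diol under Schotten–Baumann-type conditions should give the crystalline diacetylene bis-tosylate, which is stored cold and dark because such monomers polymerise in the solid state.

Step 2
Reactants: 2 hexa-2,4-diyne-1,6-diyl bis(4-methylbenzenesulfonate); 3 2,6-dimethoxybenzaldehyde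
Product: 5 1,8-bis(2,6-dimethoxyphenyl)octa-2,4,6-triyne-1,8-diol (rac/meso mixture), via 1,6-dilithiohexa-1,3,5-triyne 4 (not isolated)
Conditions: LDA (commercial solution, 4.4 equiv), THF, −78 → −30 °C; then 3 (2.2 equiv), −78 → 0 °C; H2O quench
Reagents that add atoms: none
Why: Base-induced conjugate elimination of both propargylic sulfonates through cumulenic intermediates (the 1,4-dichlorobut-2-yne → butadiynide reaction type, extended by one alkyne) should give the triyne, which is deprotonated as it forms so that the free triyne is never handled, and acetylide 1,2-addition to the non-enolisable aldehyde then gives the diol.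

Step 3
Reactants: 5 1,8-bis(2,6-dimethoxyphenyl)octa-2,4,6-triyne-1,8-diol
Product: 6 1,8-bis(2,6-dimethoxyphenyl)octa-2,4,6-triyne-1,8-dione
Conditions: activated MnO2 (excess), CH2Cl2, rt, dark; filtered, solvent exchanged to toluene without concentrating to dryness, used directly
Reagents that add atoms: none
Why: MnO2 oxidation of doubly activated (benzylic and propargylic) alcohols to ynones should leave the polyyne untouched and removes both uncontrolled carbinol centres.

Step 4
Reactants: 7 4-methylfuran-2(5H)-one
Product: 8 4-methyl-2-(trimethylsilyloxy)furan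
Conditions: TMSCl, Et3N, Et2O, 0 °C → rt; filtration, distillation
Reagents that add atoms: chlorotrimethylsilane, C[Si](C)(C)Cl
Why: Soft enolisation and O-silylation of the butenolide (silyl dienol ether formation) should give the aromatic 2-siloxyfuran.

Step 5
Reactants: 6 1,8-bis(2,6-dimethoxyphenyl)octa-2,4,6-triyne-1,8-dione; 8 4-methyl-2-(trimethylsilyloxy)furan (3 equiv)
Product: 13 1,2-bis[2-(2,6-dimethoxybenzoyl)-3,6-dihydroxy-5-methylphenyl]ethyne (each ring: C1 aroyl, C2 OH, C4 Me, C5 OH, C6 alkyne), via first 7-oxanorbornadiene cycloadduct 9 (not isolated), via mono-annulated aryl diynone silyl ether 10 (not isolated), via second 7-oxanorbornadiene cycloadduct 11 (not isolated), via bis(trimethylsilyl ether) diarylalkyne 12 (not isolated)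
Conditions: toluene, rt → 50 °C, dark, N2; then MeOH, PPTS (cat.), 0 °C → rt
Reagents that add atoms: none
Why: Each acyl-activated terminal alkyne of 6 should act as dienophile toward the electron-rich siloxyfuran in a polarised, asynchronous [4+2] cycloaddition; the 1-siloxy-7-oxanorbornadiene formed is a bridged ketal whose C–O bridge ionises with help of the siloxy oxygen, and loss of the proton at the former furan C5 aromatises it to a hydroquinone mono-silyl ether, which methanolysis frees (a silyl shift between the two oxygens would be irrelevant for the same reason). The closest known reaction type is the Diels–Alder/ring-opening aromatisation of 2-siloxy- and 2-alkoxyfurans with acetylenic esters and ketones to 4-oxyphenols. Rings B and C each close by an intermolecular [4+2] that forms the C1–C2 and C5–C6 bonds together, followed by opening of the oxygen bridge, not by a separate cyclisation. No stereocentre survives, because the bridgehead centres of 9 and 11 are destroyed on aromatisation. Orientation is needed and should follow from matched polarity: the nucleophilic furan C5 (next to the methyl group) bonds to the ynone β-carbon and the siloxy-bearing C2 to the α-carbon, which puts one oxygen ortho to the aroyl group (C2), the methyl group at C4 and the bridge-derived oxygen at C5 next to the alkyne. Site selectivity for the two terminal alkynes over the central one is also needed; it is expected because only the terminal alkynes carry a directly bound acyl group and a polarised π-bond, but it is the main uncertainty of the route.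

Step 6
Reactants: 13 1,2-bis[2-(2,6-dimethoxybenzoyl)-3,6-dihydroxy-5-methylphenyl]ethyne
Product: 14 1,2-bis[2-(2,6-dimethoxybenzoyl)-3-hydroxy-6-methoxy-5-methylphenyl]ethyne (each ring: C2 OH, C5 OMe)
Conditions: MeI (2.4 equiv), K2CO3 (2.2 equiv), acetone, rt, dark
Reagents that add atoms: iodomethane, CI
Why: Williamson etherification under chelation control: the C2–OH of each ring is held in a hydrogen bond to the aroyl carbonyl and should stay free, while the unchelated C5–OH is methylated at room temperature faster than its phenoxide can add 5-endo to the alkyne.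

Step 7
Reactants: 14 1,2-bis[2-(2,6-dimethoxybenzoyl)-3-hydroxy-6-methoxy-5-methylphenyl]ethyne
Product: 16 acredinone B, 1-[2-(2,6-dimethoxybenzoyl)-3-hydroxy-6-methoxy-5-methylphenyl]-2-[2-(2,6-dimethoxybenzoyl)-3-hydroxy-6-methoxy-5-methylphenyl]ethan-1-one, via 1H-isochromen-1-ol hemiketal 15 (not isolated)
Conditions: [JohnPhosAu(MeCN)]SbF6 (5 mol %), 1,4-dioxane/H2O (10:1), 40 °C; neutral work-up
Reagents that add atoms: water, O
Why: Neighbouring-carbonyl-assisted π-acid hydration: the aroyl oxygen should add 6-endo-dig to the gold-activated alkyne to give a 2-benzopyrylium species, water adds at C1 and hemiketal 15 opens to the 1,5-diketone; because the alkyne is C2-symmetric, either direction of oxygen delivery gives the same constitution.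

**Compound list**

1 | hexa-2,4-diyne-1,6-diol | OCC#CC#CCO | starting material
2 | hexa-2,4-diyne-1,6-diyl bis(4-methylbenzenesulfonate) | Cc1ccc(cc1)S(=O)(=O)OCC#CC#CCOS(=O)(=O)c1ccc(C)cc1 | intermediate
3 | 2,6-dimethoxybenzaldehyde | COc1cccc(OC)c1C=O | starting material
4 | 1,6-dilithiohexa-1,3,5-triyne | [Li]C#CC#CC#C[Li] | intermediate (not isolated)
5 | 1,8-bis(2,6-dimethoxyphenyl)octa-2,4,6-triyne-1,8-diol (rac/meso mixture, no defined configuration) | COc1cccc(OC)c1C(O)C#CC#CC#CC(O)c1c(OC)cccc1OC | intermediate
6 | 1,8-bis(2,6-dimethoxyphenyl)octa-2,4,6-triyne-1,8-dione | COc1cccc(OC)c1C(=O)C#CC#CC#CC(=O)c1c(OC)cccc1OC | intermediate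
7 | 4-methylfuran-2(5H)-one | CC1=CC(=O)OC1 | starting material
8 | 4-methyl-2-(trimethylsilyloxy)furan | Cc1coc(O[Si](C)(C)C)c1 | intermediate
9 | first cycloadduct: 1-(2,6-dimethoxyphenyl)-5-[3-(2,6-dimethoxybenzoyl)-6-methyl-4-(trimethylsilyloxy)-7-oxabicyclo[2.2.1]hepta-2,5-dien-2-yl]penta-2,4-diyn-1-one (racemic) | COc1cccc(OC)c1C(=O)C#CC#CC1=C(C(=O)c2c(OC)cccc2OC)C2(O[Si](C)(C)C)C=C(C)C1O2 | intermediate (not isolated)
10 | 1-(2,6-dimethoxyphenyl)-5-[2-(2,6-dimethoxybenzoyl)-6-hydroxy-5-methyl-3-(trimethylsilyloxy)phenyl]penta-2,4-diyn-1-one | COc1cccc(OC)c1C(=O)C#CC#Cc1c(O)c(C)cc(O[Si](C)(C)C)c1C(=O)c1c(OC)cccc1OC | intermediate (not isolated)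
11 | second cycloadduct: 7-oxanorbornadiene on one side, aromatised silyl ether ring on the other (racemic) | COc1cccc(OC)c1C(=O)C1=C(C#Cc2c(O)c(C)cc(O[Si](C)(C)C)c2C(=O)c2c(OC)cccc2OC)C2OC1(O[Si](C)(C)C)C=C2C | intermediate (not isolated)
12 | 1,2-bis[2-(2,6-dimethoxybenzoyl)-6-hydroxy-5-methyl-3-(trimethylsilyloxy)phenyl]ethyne | COc1cccc(OC)c1C(=O)c1c(O[Si](C)(C)C)cc(C)c(O)c1C#Cc1c(O)c(C)cc(O[Si](C)(C)C)c1C(=O)c1c(OC)cccc1OC | intermediate (not isolated)
13 | 1,2-bis[2-(2,6-dimethoxybenzoyl)-3,6-dihydroxy-5-methylphenyl]ethyne | COc1cccc(OC)c1C(=O)c1c(O)cc(C)c(O)c1C#Cc1c(O)c(C)cc(O)c1C(=O)c1c(OC)cccc1OC | intermediate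
14 | 1,2-bis[2-(2,6-dimethoxybenzoyl)-3-hydroxy-6-methoxy-5-methylphenyl]ethyne | COc1cccc(OC)c1C(=O)c1c(O)cc(C)c(OC)c1C#Cc1c(OC)c(C)cc(O)c1C(=O)c1c(OC)cccc1OC | intermediate
15 | 1-(2,6-dimethoxyphenyl)-1-hydroxy-1H-isochromene hemiketal carrying the ring-C aryl group at C3 (racemic) | COc1cccc(OC)c1C1(O)OC(c2c(OC)c(C)cc(O)c2C(=O)c2c(OC)cccc2OC)=Cc2c(OC)c(C)cc(O)c12 | intermediate (not isolated)
16 | acredinone B | COc1cccc(OC)c1C(=O)c1c(O)cc(C)c(OC)c1CC(=O)c1c(OC)c(C)cc(O)c1C(=O)c1c(OC)cccc1OC | target

**Count**

Total steps: 7. Longest linear sequence: 6 (steps 1, 2, 3, 5, 6, 7); step 4 is a one-step side branch.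

**Steps most likely to fail**

1. Step 5. What may go wrong: cycloaddition at the central alkyne (each of its carbons is δ to a carbonyl), conjugate addition of the furan without ring closure, or oligomerisation of the triynedione before the second annulation. Fallback, setting out from 3 and coming back at 14: the symmetric alkyne is made last by alkyne metathesis instead of being present from the start. Ethynylmagnesium bromide should add to 3 to give 1-(2,6-dimethoxyphenyl)prop-2-yn-1-ol F1. NBS with catalytic AgNO3 should give 3-bromo-1-(2,6-dimethoxyphenyl)prop-2-yn-1-ol F2. Cadiot–Chodkiewicz coupling with propyne (CuCl, NH2OH·HCl, n-BuNH2) should give 1-(2,6-dimethoxyphenyl)hexa-2,4-diyn-1-ol F3, and MnO2 the ynone 1-(2,6-dimethoxyphenyl)hexa-2,4-diyn-1-one F4, in which only one alkyne is acyl-activated and the other is methyl-capped. Cycloaddition with 8 as in step 5 should pass through the 7-oxanorbornadiene adduct F5 and the aryl silyl ether F6 and give, after methanolysis, (2,6-dimethoxyphenyl)[3,6-dihydroxy-4-methyl-2-(prop-1-yn-1-yl)phenyl]methanone F7. Chelation-controlled methylation (MeI, K2CO3) should give (2,6-dimethoxyphenyl)[6-hydroxy-3-methoxy-4-methyl-2-(prop-1-yn-1-yl)phenyl]methanone F8. Homodimerising alkyne metathesis (molybdenum alkylidyne with a tripodal silanolate ligand, 5 Å molecular sieves to take up but-2-yne, toluene, 80 °C) should then give 14.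

2. Step 2. What may go wrong: incomplete elimination, polymerisation of the cumulenic and polyynyl intermediates, or attack of the base at sulfur. Fallback, setting out from 3 and coming back at 5: the triyne is assembled by C4 + C2 coupling. Lithium 4-(trimethylsilyl)buta-1,3-diyn-1-ide F9 (from commercial 1,4-bis(trimethylsilyl)buta-1,3-diyne and MeLi·LiBr, THF) should add to 3 to give 1-(2,6-dimethoxyphenyl)-5-(trimethylsilyl)penta-2,4-diyn-1-ol F10. K2CO3/MeOH should give the terminal diyne 1-(2,6-dimethoxyphenyl)penta-2,4-diyn-1-ol F11. Cadiot–Chodkiewicz coupling of F11 with bromoalkyne F2 (made from 3 as described in the first fallback) should give 5.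

3. Step 7. What may go wrong: slow π-activation of the tetra-ortho-substituted alkyne, competing 5-endo attack of the neighbouring methoxy oxygen, or acid-promoted cyclodehydration or aldol closure of the product. Fallback, setting out from 14 and coming back at 16: catalytic metal activation is replaced by stoichiometric proton-induced cycloisomerisation to an isolable aromatic salt, with hydrolysis as a separate operation. TfOH (1.1 equiv, CH2Cl2, 0 °C) should give 1-(2,6-dimethoxyphenyl)-3-aryl-2-benzopyrylium triflate F12, which is precipitated with ether. Aqueous NaOAc/THF should then add water at C1 and open the pseudobase to the 1,5-diketone 16.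

**Further compounds**

F1 | step 5 | 1-(2,6-dimethoxyphenyl)prop-2-yn-1-ol (racemic) | COc1cccc(OC)c1C(O)C#C
F2 | step 5 | 3-bromo-1-(2,6-dimethoxyphenyl)prop-2-yn-1-ol (racemic) | COc1cccc(OC)c1C(O)C#CBr
F3 | step 5 | 1-(2,6-dimethoxyphenyl)hexa-2,4-diyn-1-ol (racemic) | COc1cccc(OC)c1C(O)C#CC#CC
F4 | step 5 | 1-(2,6-dimethoxyphenyl)hexa-2,4-diyn-1-one | COc1cccc(OC)c1C(=O)C#CC#CC
F5 | step 5 | 7-oxanorbornadiene cycloadduct of F4 and 8 (racemic, not isolated) | COc1cccc(OC)c1C(=O)C1=C(C#CC)C2OC1(O[Si](C)(C)C)C=C2C
F6 | step 5 | (2,6-dimethoxyphenyl)[3-hydroxy-4-methyl-2-(prop-1-yn-1-yl)-6-(trimethylsilyloxy)phenyl]methanone (not isolated) | COc1cccc(OC)c1C(=O)c1c(O[Si](C)(C)C)cc(C)c(O)c1C#CC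
F7 | step 5 | (2,6-dimethoxyphenyl)[3,6-dihydroxy-4-methyl-2-(prop-1-yn-1-yl)phenyl]methanone | COc1cccc(OC)c1C(=O)c1c(O)cc(C)c(O)c1C#CC
F8 | step 5 | (2,6-dimethoxyphenyl)[6-hydroxy-3-methoxy-4-methyl-2-(prop-1-yn-1-yl)phenyl]methanone | COc1cccc(OC)c1C(=O)c1c(O)cc(C)c(OC)c1C#CC
F9 | step 2 | lithium 4-(trimethylsilyl)buta-1,3-diyn-1-ide (not isolated) | [Li]C#CC#C[Si](C)(C)C
F10 | step 2 | 1-(2,6-dimethoxyphenyl)-5-(trimethylsilyl)penta-2,4-diyn-1-ol (racemic) | COc1cccc(OC)c1C(O)C#CC#C[Si](C)(C)C
F11 | step 2 | 1-(2,6-dimethoxyphenyl)penta-2,4-diyn-1-ol (racemic) | COc1cccc(OC)c1C(O)C#CC#C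
F12 | step 7 | 1-(2,6-dimethoxyphenyl)-3-[2-(2,6-dimethoxybenzoyl)-3-hydroxy-6-methoxy-5-methylphenyl]-8-hydroxy-5-methoxy-6-methyl-2-benzopyrylium trifluoromethanesulfonate | COc1cccc(OC)c1-c1[o+]c(-c2c(OC)c(C)cc(O)c2C(=O)c2c(OC)cccc2OC)cc2c(OC)c(C)cc(O)c12.[O-]S(=O)(=O)C(F)(F)F
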